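**Retrosynthetic overview** (lignan numbering C7/C8/C9 for the glycerol chain; ring A = guaiacyl ring, ring B = syringyl ring, ring C = benzene ring of the benzofuran, ring D = dihydrofuran ring with C2 and C3)
1. The target is the erythro (7S,8R) arylglycerol β-aryl ether of a trans-(2R,3S) phenylcoumaran; the last two operations only unmask it (imide to the C9 carbinol, dioxolane to the ring C aldehyde).
2. Key disconnection C7–C8: C8 carries the ether oxygen to ring B and C9, a primary carbinol that can be carried as an acyl group, so C8–H is the enolisable α-position of an aryloxyacetyl imide; C7 is a benzylic carbinol on ring A, i.e. the carbonyl carbon of non-enolisable vanillin. An auxiliary-controlled, MgCl2-catalysed direct anti-glycolate aldol joins the halves and sets C7 and C8 together.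
3. The imide comes from the ring B phenol and an N-bromoacetyl oxazolidinone (O–CH2 bond).
4. Ring D is the only ring made: a rhodium carbene from an aryldiazoacetate inserts into the ring B benzylic ether C–H (C2–C3 bond; the catalyst sets C2, base epimerisation relays C3 to trans). The diazo ester comes from Pd coupling of ethyl diazoacetate with an aryl iodide.
5. The ether precursor is assembled by Mitsunobu union of O-benzylsyringyl alcohol with 5-iodovanillin; rings A, B and C are bought as vanillin acetate, syringaldehyde and 5-iodovanillin.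

Key step: step 11

Remark: Rh2(S-PTTL)4 (dirhodium tetrakis[N-phthaloyl-(S)-tert-leucinate]) is assumed to give the (2R) configuration at the insertion carbon, by analogy with 2-(arylmethoxy)phenyl diazoacetates; if the opposite sense is found, Rh2(R-PTTL)4 takes its place and nothing else changes.

**Step 1**
Reactants: 1 syringaldehyde
Product: 2 4-(benzyloxy)-3,5-dimethoxybenzaldehyde
Conditions: BnBr, K2CO3, DMF, 60 °C
Reagents that add atoms: benzyl bromide, BrCc1ccccc1
Why: Williamson etherification of the acidic para-formyl phenoxide; a benzyl ether is chosen because it keeps the para oxygen non-ionisable through the later base steps.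

**Step 2**
Reactants: 2 4-(benzyloxy)-3,5-dimethoxybenzaldehyde
Product: 3 [4-(benzyloxy)-3,5-dimethoxyphenyl]methanol
Conditions: NaBH4, MeOH–THF, 0 °C
Reagents that add atoms: none
Why: Borohydride reduction of an aryl aldehyde to the benzylic alcohol.

**Step 3**
Reactants: 3 [4-(benzyloxy)-3,5-dimethoxyphenyl]methanol; 4 5-iodovanillin
Product: 5 4-{[4-(benzyloxy)-3,5-dimethoxybenzyl]oxy}-3-iodo-5-methoxybenzaldehyde
Conditions: PPh3, DIAD, THF, 0 °C to rt
Reagents that add atoms: none
Why: Mitsunobu etherification; the ortho-iodo, para-formyl phenol is an acidic pronucleophile and the primary benzylic alcohol is activated as its alkoxyphosphonium salt.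

**Step 4**
Reactants: 5 4-{[4-(benzyloxy)-3,5-dimethoxybenzyl]oxy}-3-iodo-5-methoxybenzaldehyde
Product: 6 2-(4-{[4-(benzyloxy)-3,5-dimethoxybenzyl]oxy}-3-iodo-5-methoxyphenyl)-1,3-dioxolane
Conditions: (TMSOCH2)2, TMSOTf (5 mol %), CH2Cl2, −78 to −20 °C; Et3N quench
Reagents that add atoms: 1,2-bis(trimethylsilyloxy)ethane, C[Si](C)(C)OCCO[Si](C)(C)C
Why: Silyl-triflate-catalysed acetalisation with the bis-silyl glycol masks the aldehyde against hydride and enolate chemistry, under conditions cold and brief enough for the electron-rich benzyl aryl ether.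

**Step 5**
Reactants: 6 2-(4-{[4-(benzyloxy)-3,5-dimethoxybenzyl]oxy}-3-iodo-5-methoxyphenyl)-1,3-dioxolane; 7 ethyl diazoacetate
Product: 8 ethyl 2-diazo-2-[2-{[4-(benzyloxy)-3,5-dimethoxybenzyl]oxy}-5-(1,3-dioxolan-2-yl)-3-methoxyphenyl]acetate
Conditions: Pd(PPh3)4 (5 mol %), Ag2CO3 (0.5 equiv), Et3N (1.3 equiv), toluene, rt
Reagents that add atoms: none
Why: Pd-catalysed cross-coupling of an aryl iodide with the C–H bond of an acceptor diazo ester, which retains the diazo group (oxidative addition, silver-assisted iodide abstraction, C-palladation of the diazo ester, reductive elimination).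

**Step 6**
Reactants: 8 ethyl 2-diazo-2-[2-{[4-(benzyloxy)-3,5-dimethoxybenzyl]oxy}-5-(1,3-dioxolan-2-yl)-3-methoxyphenyl]acetate
Product: 10 ethyl (2R,3R)-2-[4-(benzyloxy)-3,5-dimethoxyphenyl]-5-(1,3-dioxolan-2-yl)-7-methoxy-2,3-dihydro-1-benzofuran-3-carboxylate (trans ester), via cis ester 9 (not isolated)
Conditions: Rh2(S-PTTL)4 (1 mol %), toluene, −60 °C; then NaOEt (0.3 equiv), EtOH, 0 °C to rt
Reagents that add atoms: none
Why: Enantioselective intramolecular 1,5 C–H insertion of the donor/acceptor rhodium carbene into the ether CH2 (activated by oxygen and the electron-rich aryl group) should close ring D cis with C2 set by the catalyst; ethoxide then epimerises only C3 (α to the ester) to the more stable trans ester, C2 being fixed because its para oxygen is benzylated.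

**Step 7**
Reactants: 10 ethyl (2R,3R)-2-[4-(benzyloxy)-3,5-dimethoxyphenyl]-5-(1,3-dioxolan-2-yl)-7-methoxy-2,3-dihydro-1-benzofuran-3-carboxylate
Product: 11 [(2R,3S)-2-[4-(benzyloxy)-3,5-dimethoxyphenyl]-5-(1,3-dioxolan-2-yl)-7-methoxy-2,3-dihydro-1-benzofuran-3-yl]methanol
Conditions: LiBH4, MeOH (2 equiv), THF, 0 °C to rt
Reagents that add atoms: none
Why: Borohydride reduction of the ester to the primary alcohol leaves the acetal and benzyl ether untouched and makes C3 configurationally fixed (the descriptor changes from 3R to 3S by priority only).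

**Step 8**
Reactants: 11 [(2R,3S)-2-[4-(benzyloxy)-3,5-dimethoxyphenyl]-5-(1,3-dioxolan-2-yl)-7-methoxy-2,3-dihydro-1-benzofuran-3-yl]methanol
Product: 12 4-[(2R,3S)-5-(1,3-dioxolan-2-yl)-3-(hydroxymethyl)-7-methoxy-2,3-dihydro-1-benzofuran-2-yl]-2,6-dimethoxyphenol
Conditions: H2 (1 atm), 10% Pd/C, EtOAc–EtOH, rt, stopped after one equivalent
Reagents that add atoms: none
Why: Hydrogenolysis of the aryl benzyl ether under neutral conditions should be faster than cleavage of the cyclic benzylic C2–O bond or of the aryl dioxolane.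

**Step 9**
Reactants: 13 (R)-4-benzyl-1,3-oxazolidin-2-one; 14 bromoacetyl bromide
Product: 15 (R)-4-benzyl-3-(bromoacetyl)-1,3-oxazolidin-2-one
Conditions: n-BuLi, THF, −78 °C; then 14, −78 to 0 °C
Reagents that add atoms: none
Why: N-acylation of the lithiated oxazolidinone by the acid bromide, which is far more reactive than the alkyl bromide.

**Step 10**
Reactants: 12 4-[(2R,3S)-5-(1,3-dioxolan-2-yl)-3-(hydroxymethyl)-7-methoxy-2,3-dihydro-1-benzofuran-2-yl]-2,6-dimethoxyphenol; 15 (R)-4-benzyl-3-(bromoacetyl)-1,3-oxazolidin-2-one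
Product: 16 (R)-4-benzyl-3-({4-[(2R,3S)-5-(1,3-dioxolan-2-yl)-3-(hydroxymethyl)-7-methoxy-2,3-dihydro-1-benzofuran-2-yl]-2,6-dimethoxyphenoxy}acetyl)-1,3-oxazolidin-2-one
Conditions: K2CO3, acetone, rt
Reagents that add atoms: none
Why: Williamson alkylation; only the phenol is ionised by carbonate, and SN2 displacement at the α-bromo imide should outrun acyl attack by the hindered 2,6-dimethoxyphenoxide.

**Step 11**
Reactants: 16 (R)-4-benzyl-3-({4-[(2R,3S)-5-(1,3-dioxolan-2-yl)-3-(hydroxymethyl)-7-methoxy-2,3-dihydro-1-benzofuran-2-yl]-2,6-dimethoxyphenoxy}acetyl)-1,3-oxazolidin-2-one; 17 vanillin acetate (4-formyl-2-methoxyphenyl acetate)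
Product: 18 (4R)-3-[(2S,3S)-3-(4-acetoxy-3-methoxyphenyl)-2-{4-[(2R,3S)-5-(1,3-dioxolan-2-yl)-7-methoxy-3-{[(trimethylsilyl)oxy]methyl}-2,3-dihydro-1-benzofuran-2-yl]-2,6-dimethoxyphenoxy}-3-[(trimethylsilyl)oxy]propanoyl]-4-benzyl-1,3-oxazolidin-2-one
Conditions: TMSCl (3.2 equiv), Et3N (4 equiv), EtOAc, rt, 30 min; then MgCl2 (20 mol %), 17 (1.3 equiv), rt, 24–36 h; pH 7 buffer work-up
Reagents that add atoms: chlorotrimethylsilane, C[Si](C)(C)Cl
Why: Proposed new method: MgCl2 chelates the two imide carbonyls of 16, Et3N removes the acidified C8–H to give the chelated Z-enolate (aryloxy cis to O–Mg), aldehyde 17 binds the same magnesium and adds through a boat-like six-membered transition state, and TMSCl silylates the magnesium aldolate, which turns the metal over and shuts off retro-aldol; the hydroxymethyl group on C3 of ring D is silylated in the same flask beforehand, so it needs no separate protection. The closest known reaction type is the MgCl2/Et3N/TMSCl-catalysed direct anti-aldol of N-propionyl and other N-alkanoyl oxazolidinones with non-enolisable aromatic aldehydes, and boron-mediated syn-aldols of N-aryloxyacetyl oxazolidinones show that such glycolate imides enolise cleanly to Z-enolates; what is new is the α-aryloxy substituent in the magnesium manifold. No ring is closed. C8 should be set by the (R)-benzyl group of the auxiliary, which shields one face of the chelated enolate as in alkylations of such enolates (attack anti to benzyl, 8R after reduction), and C7 relative to C8 by the boat transition state (anti, i.e. erythro, 7S). The step needs anti over syn selectivity, one enolate face and a single electrophilic carbonyl: auxiliary and chelate should secure the first two, the two ortho methoxy groups hinder a competing five-membered chelate through the ether oxygen, the ring C aldehyde is masked as a dioxolane so that 17 is the only aldehyde present, and its para-acetoxy group makes it more electrophilic than a para-alkoxy benzaldehyde.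

**Step 12**
Reactants: 18 the bis-silylated anti-aldol adduct
Product: 20 (1S,2R)-2-{4-[(2R,3S)-5-(1,3-dioxolan-2-yl)-3-(hydroxymethyl)-7-methoxy-2,3-dihydro-1-benzofuran-2-yl]-2,6-dimethoxyphenoxy}-1-(4-hydroxy-3-methoxyphenyl)propane-1,3-diol, via bis-silyl ether 19 (not isolated)
Conditions: LiBH4 (4 equiv), MeOH (4 equiv), THF, 0 °C to rt; then K2CO3, MeOH, rt
Reagents that add atoms: none
Why: Reductive cleavage of the imide at the exocyclic carbonyl (activated by the α-aryloxy group) gives the C9 carbinol and frees the auxiliary, the aryl acetate is reduced off in the same operation, and methanolysis removes both trimethylsilyl ethers; no stereocentre is touched.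

**Step 13**
Reactants: 20 the dioxolane-protected target
Product: 21 (2R,3S)-2-(4-{[(1S,2R)-1,3-dihydroxy-1-(4-hydroxy-3-methoxyphenyl)propan-2-yl]oxy}-3,5-dimethoxyphenyl)-3-(hydroxymethyl)-7-methoxy-2,3-dihydro-1-benzofuran-5-carbaldehyde (target, CID53356209)
Conditions: 0.2 M HCl, THF–H2O (4:1), 0 °C to rt
Reagents that add atoms: water, O
Why: Acid hydrolysis of the dioxolane of an electron-rich benzaldehyde should be much faster than ionisation at the para-hydroxybenzylic C7 or opening of ring D, so the erythro and trans relationships should be kept.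

**Compound list**
1 | syringaldehyde (4-hydroxy-3,5-dimethoxybenzaldehyde) | COc1cc(C=O)cc(OC)c1O | starting material
2 | 4-(benzyloxy)-3,5-dimethoxybenzaldehyde | COc1cc(C=O)cc(OC)c1OCc1ccccc1 | intermediate
3 | [4-(benzyloxy)-3,5-dimethoxyphenyl]methanol | COc1cc(CO)cc(OC)c1OCc1ccccc1 | intermediate
4 | 5-iodovanillin (4-hydroxy-3-iodo-5-methoxybenzaldehyde) | COc1cc(C=O)cc(I)c1O | starting material
5 | 4-{[4-(benzyloxy)-3,5-dimethoxybenzyl]oxy}-3-iodo-5-methoxybenzaldehyde | COc1cc(C=O)cc(I)c1OCc1cc(OC)c(OCc2ccccc2)c(OC)c1 | intermediate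
6 | 2-(4-{[4-(benzyloxy)-3,5-dimethoxybenzyl]oxy}-3-iodo-5-methoxyphenyl)-1,3-dioxolane | COc1cc(C2OCCO2)cc(I)c1OCc1cc(OC)c(OCc2ccccc2)c(OC)c1 | intermediate
7 | ethyl diazoacetate | CCOC(=O)C=[N+]=[N-] | starting material
8 | ethyl 2-diazo-2-[2-{[4-(benzyloxy)-3,5-dimethoxybenzyl]oxy}-5-(1,3-dioxolan-2-yl)-3-methoxyphenyl]acetate | CCOC(=O)C(=[N+]=[N-])c1cc(C2OCCO2)cc(OC)c1OCc1cc(OC)c(OCc2ccccc2)c(OC)c1 | intermediate
9 | ethyl (2R,3S)-2-[4-(benzyloxy)-3,5-dimethoxyphenyl]-5-(1,3-dioxolan-2-yl)-7-methoxy-2,3-dihydro-1-benzofuran-3-carboxylate (cis ester) | COc1cc([C@@H]2Oc3c(OC)cc(C4OCCO4)cc3[C@@H]2C(=O)OCC)cc(OC)c1OCc1ccccc1 | intermediate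
10 | ethyl (2R,3R)-2-[4-(benzyloxy)-3,5-dimethoxyphenyl]-5-(1,3-dioxolan-2-yl)-7-methoxy-2,3-dihydro-1-benzofuran-3-carboxylate (trans ester) | COc1cc([C@@H]2Oc3c(OC)cc(C4OCCO4)cc3[C@H]2C(=O)OCC)cc(OC)c1OCc1ccccc1 | intermediate
11 | [(2R,3S)-2-[4-(benzyloxy)-3,5-dimethoxyphenyl]-5-(1,3-dioxolan-2-yl)-7-methoxy-2,3-dihydro-1-benzofuran-3-yl]methanol | COc1cc([C@@H]2Oc3c(OC)cc(C4OCCO4)cc3[C@H]2CO)cc(OC)c1OCc1ccccc1 | intermediate
12 | 4-[(2R,3S)-5-(1,3-dioxolan-2-yl)-3-(hydroxymethyl)-7-methoxy-2,3-dihydro-1-benzofuran-2-yl]-2,6-dimethoxyphenol | COc1cc([C@@H]2Oc3c(OC)cc(C4OCCO4)cc3[C@H]2CO)cc(OC)c1O | intermediate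
13 | (R)-4-benzyl-1,3-oxazolidin-2-one | O=C1N[C@H](Cc2ccccc2)CO1 | starting material
14 | bromoacetyl bromide | BrCC(Br)=O | starting material
15 | (R)-4-benzyl-3-(bromoacetyl)-1,3-oxazolidin-2-one | O=C(CBr)N1[C@H](Cc2ccccc2)COC1=O | intermediate
16 | (R)-4-benzyl-3-({4-[(2R,3S)-5-(1,3-dioxolan-2-yl)-3-(hydroxymethyl)-7-methoxy-2,3-dihydro-1-benzofuran-2-yl]-2,6-dimethoxyphenoxy}acetyl)-1,3-oxazolidin-2-one | COc1cc([C@@H]2Oc3c(OC)cc(C4OCCO4)cc3[C@H]2CO)cc(OC)c1OCC(=O)N1[C@H](Cc2ccccc2)COC1=O | intermediate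
17 | vanillin acetate (4-formyl-2-methoxyphenyl acetate) | COc1cc(C=O)ccc1OC(C)=O | starting material
18 | (4R)-3-[(2S,3S)-3-(4-acetoxy-3-methoxyphenyl)-2-{4-[(2R,3S)-5-(1,3-dioxolan-2-yl)-7-methoxy-3-{[(trimethylsilyl)oxy]methyl}-2,3-dihydro-1-benzofuran-2-yl]-2,6-dimethoxyphenoxy}-3-[(trimethylsilyl)oxy]propanoyl]-4-benzyl-1,3-oxazolidin-2-one | COc1cc([C@H](O[Si](C)(C)C)[C@@H](C(=O)N2[C@H](Cc3ccccc3)COC2=O)Oc2c(OC)cc([C@@H]3Oc4c(OC)cc(C5OCCO5)cc4[C@H]3CO[Si](C)(C)C)cc2OC)ccc1OC(C)=O | intermediate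
19 | (2R,3S)-2-{4-[(2R,3S)-5-(1,3-dioxolan-2-yl)-7-methoxy-3-{[(trimethylsilyl)oxy]methyl}-2,3-dihydro-1-benzofuran-2-yl]-2,6-dimethoxyphenoxy}-3-(4-hydroxy-3-methoxyphenyl)-3-[(trimethylsilyl)oxy]propan-1-ol (bis-silyl ether) | COc1cc([C@H](O[Si](C)(C)C)[C@@H](CO)Oc2c(OC)cc([C@@H]3Oc4c(OC)cc(C5OCCO5)cc4[C@H]3CO[Si](C)(C)C)cc2OC)ccc1O | intermediate
20 | (1S,2R)-2-{4-[(2R,3S)-5-(1,3-dioxolan-2-yl)-3-(hydroxymethyl)-7-methoxy-2,3-dihydro-1-benzofuran-2-yl]-2,6-dimethoxyphenoxy}-1-(4-hydroxy-3-methoxyphenyl)propane-1,3-diol | COc1cc([C@H](O)[C@@H](CO)Oc2c(OC)cc([C@@H]3Oc4c(OC)cc(C5OCCO5)cc4[C@H]3CO)cc2OC)ccc1O | intermediate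
21 | (2R,3S)-2-(4-{[(1S,2R)-1,3-dihydroxy-1-(4-hydroxy-3-methoxyphenyl)propan-2-yl]oxy}-3,5-dimethoxyphenyl)-3-(hydroxymethyl)-7-methoxy-2,3-dihydro-1-benzofuran-5-carbaldehyde | COc1cc([C@H](O)[C@@H](CO)Oc2c(OC)cc([C@@H]3Oc4c(OC)cc(C=O)cc4[C@H]3CO)cc2OC)ccc1O | target

**Totals**
Total step count: 13. Longest linear sequence: 12 steps (steps 1–8 and 10–13, from syringaldehyde); step 9 is a one-step side branch.

**Steps most likely to fail**

Step 11 (proposed new method). What may go wrong: the aryloxy and ortho-methoxy oxygens may compete for magnesium and erode anti/syn and facial selectivity; addition to the electron-rich aldehyde may be slow, allowing retro-aldol before silylation; or the dioxolane may be opened by the Lewis acid/silyl chloride pair. The fallback uses known chemistry, a boron-mediated syn-glycolate aldol followed by inversion at C7. It sets out from 12 and comes back at 20. Commercial (S)-4-benzyl-1,3-oxazolidin-2-one is acylated with 14 (n-BuLi, THF, −78 °C) to give (S)-4-benzyl-3-(bromoacetyl)-1,3-oxazolidin-2-one F1, which alkylates 12 (K2CO3, acetone) to the enantiomeric-auxiliary imide F2. Enolisation with Bu2BOTf/i-Pr2NEt in CH2Cl2 at −78 °C (one extra equivalent of Bu2BOTf carries the primary alcohol as its borinate) and addition of 17, then buffered oxidative work-up, should give the syn (threo, 7R,8R-type) aldol adduct F3; in the non-chelated boron enolate the (S)-auxiliary gives the same C8 configuration as the main route. Mitsunobu reaction with 4-nitrobenzoic acid (PPh3, DIAD, THF) should invert the benzylic carbinol and also esterify the primary alcohol, giving the bis(4-nitrobenzoate) F4. LiBH4 followed by K2CO3/MeOH then cleaves auxiliary, acetate and both nitrobenzoates to give 20.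

Step 6. What may go wrong: insufficient or reversed enantiofacial discrimination at the carbene with this tri-oxygenated benzyl ether, or base-induced opening and reclosure of ring D through the ester enolate during epimerisation, which would erode the configuration at C2. The fallback gives up asymmetric catalysis for a racemic synthesis with resolution. It sets out from 8 and comes back at 11. Insertion with achiral Rh2(OAc)4 in CH2Cl2 gives the racemic cis ester F5, NaOEt/EtOH gives the racemic trans ester F6, and LiBH4 gives the racemic trans alcohol F7. F7 is resolved by preparative chromatography on a chiral stationary phase to supply the (2R,3S) enantiomer 11.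

Step 5. What may go wrong: slow oxidative addition and transmetalation at the ortho-alkoxy aryl iodide, with palladium-mediated decomposition of the diazo ester (carbene dimerisation) taking over. The fallback builds the aryl–carbon bond first and introduces the diazo group afterwards. It sets out from 6 and comes back at 8. Negishi-type coupling of 6 with the Reformatsky reagent BrZnCH2CO2Et (Pd2(dba)3/XPhos, THF, 60 °C) gives ethyl [2-{[4-(benzyloxy)-3,5-dimethoxybenzyl]oxy}-5-(1,3-dioxolan-2-yl)-3-methoxyphenyl]acetate F8. Regitz diazo transfer (4-acetamidobenzenesulfonyl azide, DBU, MeCN) then gives 8.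

**Further compounds**
F1 | step 11 | (S)-4-benzyl-3-(bromoacetyl)-1,3-oxazolidin-2-one | O=C(CBr)N1[C@@H](Cc2ccccc2)COC1=O
F2 | step 11 | (S)-4-benzyl-3-({4-[(2R,3S)-5-(1,3-dioxolan-2-yl)-3-(hydroxymethyl)-7-methoxy-2,3-dihydro-1-benzofuran-2-yl]-2,6-dimethoxyphenoxy}acetyl)-1,3-oxazolidin-2-one | COc1cc([C@@H]2Oc3c(OC)cc(C4OCCO4)cc3[C@H]2CO)cc(OC)c1OCC(=O)N1[C@@H](Cc2ccccc2)COC1=O
F3 | step 11 | (4S)-3-[(2S,3R)-3-(4-acetoxy-3-methoxyphenyl)-2-{4-[(2R,3S)-5-(1,3-dioxolan-2-yl)-3-(hydroxymethyl)-7-methoxy-2,3-dihydro-1-benzofuran-2-yl]-2,6-dimethoxyphenoxy}-3-hydroxypropanoyl]-4-benzyl-1,3-oxazolidin-2-one (syn adduct) | COc1cc([C@@H](O)[C@@H](C(=O)N2[C@@H](Cc3ccccc3)COC2=O)Oc2c(OC)cc([C@@H]3Oc4c(OC)cc(C5OCCO5)cc4[C@H]3CO)cc2OC)ccc1OC(C)=O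
F4 | step 11 | bis(4-nitrobenzoate) of the C7-inverted adduct, (4S)-auxiliary, (2S,3S)-propanoyl unit | COc1cc([C@H](OC(=O)c2ccc(cc2)[N+](=O)[O-])[C@@H](C(=O)N2[C@@H](Cc3ccccc3)COC2=O)Oc2c(OC)cc([C@@H]3Oc4c(OC)cc(C5OCCO5)cc4[C@H]3COC(=O)c4ccc(cc4)[N+](=O)[O-])cc2OC)ccc1OC(C)=O
F5 | step 6 | racemic cis ethyl 2-[4-(benzyloxy)-3,5-dimethoxyphenyl]-5-(1,3-dioxolan-2-yl)-7-methoxy-2,3-dihydro-1-benzofuran-3-carboxylate | COc1cc([C@@H]2Oc3c(OC)cc(C4OCCO4)cc3[C@@H]2C(=O)OCC)cc(OC)c1OCc1ccccc1.COc1cc([C@H]2Oc3c(OC)cc(C4OCCO4)cc3[C@H]2C(=O)OCC)cc(OC)c1OCc1ccccc1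
F6 | step 6 | racemic trans ethyl 2-[4-(benzyloxy)-3,5-dimethoxyphenyl]-5-(1,3-dioxolan-2-yl)-7-methoxy-2,3-dihydro-1-benzofuran-3-carboxylate | COc1cc([C@@H]2Oc3c(OC)cc(C4OCCO4)cc3[C@H]2C(=O)OCC)cc(OC)c1OCc1ccccc1.COc1cc([C@H]2Oc3c(OC)cc(C4OCCO4)cc3[C@@H]2C(=O)OCC)cc(OC)c1OCc1ccccc1
F7 | step 6 | racemic trans [2-[4-(benzyloxy)-3,5-dimethoxyphenyl]-5-(1,3-dioxolan-2-yl)-7-methoxy-2,3-dihydro-1-benzofuran-3-yl]methanol | COc1cc([C@@H]2Oc3c(OC)cc(C4OCCO4)cc3[C@H]2CO)cc(OC)c1OCc1ccccc1.COc1cc([C@H]2Oc3c(OC)cc(C4OCCO4)cc3[C@@H]2CO)cc(OC)c1OCc1ccccc1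
F8 | step 5 | ethyl [2-{[4-(benzyloxy)-3,5-dimethoxybenzyl]oxy}-5-(1,3-dioxolan-2-yl)-3-methoxyphenyl]acetate | CCOC(=O)Cc1cc(C2OCCO2)cc(OC)c1OCc1cc(OC)c(OCc2ccccc2)c(OC)c1
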